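**Retrosynthetic overview**

1. The last C–C bond is lactone C3–CH2(ring B), made by trans-selective alkylation of the enolate of the (S)-4-arylmethyl-oxolan-2-one 35 (ring A half, diol arm already in place) with benzylic bromide 19; fluoride and then hydrogenolysis finish.
2. The strategy rests on ring B (C3a, C4, C5, C6, C7, C7a of the dihydrobenzofuran), a 1,2,3,5-tetrasubstituted benzene that shares C7a–O1 and C3a–C3 with the dihydrofuran. Four of its carbons come from C3–C6 of a 3-alkoxy-6-chloro-4-methoxypyridazine and two from a terminal alkyne hung on O1–C2–C3, so one intramolecular inverse-demand Diels–Alder reaction with loss of N2 closes arene and dihydrofuran together (bonds C3a–C7a and C4–C5).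
3. Both stereocentres of that half sit on the tether: anti-selective Marshall propargylation of O-benzylvanillin with an (R)-propargylic mesylate, then O-arylation with 3,6-dichloro-4-methoxypyridazine. The chlorine later becomes CH2Br.
4. Ring A half: 5-bromovanillin, Stobbe condensation, Rh-catalysed asymmetric hydrogenation and lactonisation; the diol arm follows by Pd-catalysed α-arylation and a magnesium-catalysed Evans anti-aldol reaction.
5. Ring order: benzene ring B plus dihydrofuran in step 8 and, independently, the butyrolactone in step 14; the halves are joined in step 21.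

Key step: step 8

**Remarks**

- Abbreviations: Bn = benzyl, TIPS = triisopropylsilyl, TMS = trimethylsilyl. Benzofuran atoms are numbered O1, C2, C3, C3a, C4–C7, C7a.
- The primary oxygen carries TIPS, not TBS, because a TBS group would be expected to migrate to the neighbouring benzylic alkoxide during the etherification of step 7.
- Assumption: alkoxide displaces the chlorine at C3 of 3,6-dichloro-4-methoxypyridazine, the one next to the methoxy group. The site is to be confirmed by HMBC/NOE on 14; a site-unambiguous alternative is given at the end.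
- The stereochemical sense of steps 3, 5, 13 and 18 is assigned from the accepted models and should be confirmed on the first isolated product of each.

**Route**

Step 1
Reactants: 1 methyl glycolate
Product: 2 methyl (triisopropylsilyloxy)acetate
Conditions: TIPSCl, imidazole, DMF, rt
Reagents that add atoms: chlorotriisopropylsilane CC(C)[Si](Cl)(C(C)C)C(C)C
Why: Imidazole-promoted silylation of a primary alcohol; TIPS should survive 190 °C and should not migrate in step 7.

Step 2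
Reactants: 2 methyl (triisopropylsilyloxy)acetate; 3 ethynyltrimethylsilane
Product: 5 1-(TIPSO)-4-(trimethylsilyl)but-3-yn-2-one, via lithium (trimethylsilyl)acetylide 4 (not isolated)
Conditions: 3, n-BuLi, THF, −78 °C; BF3·OEt2; then 2, −78 °C; aq NH4Cl
Reagents that add atoms: none
Why: BF3-mediated acylation of a lithium acetylide by an ester stops at the ynone because the tetrahedral adduct is held as a fluoroborate until work-up.

Step 3
Reactants: 5 1-(TIPSO)-4-(trimethylsilyl)but-3-yn-2-one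
Product: 6 (R)-1-(TIPSO)-4-(trimethylsilyl)but-3-yn-2-ol
Conditions: Ru[(S,S)-TsDPEN](p-cymene) (2 mol %, preformed from RuCl[(S,S)-TsDPEN](p-cymene) and KOH), i-PrOH, rt
Reagents that add atoms: none
Why: Noyori asymmetric transfer hydrogenation of an alkynyl ketone; the S,S catalyst places the alkyne where the aryl group of an aryl ketone sits, which should give the carbinol that is R here because CH2OSi outranks the alkyne.

Step 4
Reactants: 6 (R)-1-(TIPSO)-4-(trimethylsilyl)but-3-yn-2-ol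
Product: 7 (R)-1-(TIPSO)-4-(trimethylsilyl)but-3-yn-2-yl methanesulfonate
Conditions: MsCl, Et3N, CH2Cl2, −78 → 0 °C; used crude
Reagents that add atoms: methanesulfonyl chloride CS(=O)(=O)Cl
Why: O-sulfonylation leaves the C–O bond untouched, so the R configuration is kept and the leaving group for the SN2' step is in place.

Step 5
Reactants: 7 (R)-1-(TIPSO)-4-(trimethylsilyl)but-3-yn-2-yl methanesulfonate; 8 4-(benzyloxy)-3-methoxybenzaldehyde
Product: 10 (1R,2S)-1-(4-BnO-3-methoxyphenyl)-2-(TIPSOCH2)-4-(trimethylsilyl)but-3-yn-1-ol, via (M)-allenylindium 9 (not isolated)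
Conditions: PdCl2(dppf) (5 mol %), InI (1.5 equiv), THF/HMPA 3:1, rt
Reagents that add atoms: none
Why: Marshall propargylation: zerovalent palladium displaces the mesylate anti (SN2'), transmetalation with monovalent indium iodide gives allenylindium 9, and its closed SE2' addition to the aldehyde sets C2 with net inversion (S) and the carbinol carbon anti to it (R); any syn isomer should be removable by chromatography.

Step 6
Reactants: 10 (1R,2S)-1-(4-BnO-3-methoxyphenyl)-2-(TIPSOCH2)-4-(trimethylsilyl)but-3-yn-1-ol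
Product: 11 (1R,2S)-1-(4-BnO-3-methoxyphenyl)-2-(TIPSOCH2)but-3-yn-1-ol
Conditions: K2CO3 (0.2 equiv), MeOH, 0 °C → rt
Reagents that add atoms: none
Why: Base-catalysed methanolysis cleaves only the alkynyl C–Si bond; the O–TIPS ether and both stereocentres are not affected.

Step 7
Reactants: 11 (1R,2S)-1-(4-BnO-3-methoxyphenyl)-2-(TIPSOCH2)but-3-yn-1-ol; 12 3,6-dichloro-4-methoxypyridazine
Product: 14 6-chloro-4-methoxy-3-{[(1R,2S)-1-(4-BnO-3-methoxyphenyl)-2-(TIPSOCH2)but-3-yn-1-yl]oxy}pyridazine, via sodium alkoxide 13 (not isolated)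
Conditions: NaH (1.1 equiv), THF, 0 °C, 15 min; then 12 (1.2 equiv), 0 °C → rt
Reagents that add atoms: none
Why: Addition–elimination (SNAr) with retention at the carbinol carbon: attack at C3 places the negative charge on N2, which is not conjugated to the C4 methoxy donor, whereas attack at C6 must load N1, the atom para to that donor, so the chlorine next to the methoxy group is expected to leave.

Step 8
Reactants: 14 6-chloro-4-methoxy-3-{[(1R,2S)-1-(4-BnO-3-methoxyphenyl)-2-(TIPSOCH2)but-3-yn-1-yl]oxy}pyridazine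
Product: 16 (2R,3S)-2-(4-BnO-3-methoxyphenyl)-5-chloro-7-methoxy-3-(TIPSOCH2)-2,3-dihydro-1-benzofuran, via diazabicyclooctatriene adduct 15 (not isolated)
Conditions: 1,3,5-triisopropylbenzene (0.01 M), 2,6-di-tert-butyl-4-methylpyridine (0.2 equiv), Ar, sealed tube, 190 °C
Reagents that add atoms: none
Why: The terminal alkyne adds as the 2π partner across C3 and C6 of the electron-poor diazine (intramolecular inverse-demand Diels–Alder reaction) to give the 2,3-diazabicyclo[2.2.2]octatriene 15, which loses N2 by retro-[4+2] cycloreversion and so becomes benzene ring B with the new bonds C3a–C7a and C4–C5. The closest known reaction is the thermal cyclisation of 3-(but-3-ynyloxy)pyridazines to 2,3-dihydrobenzofurans; the C4 methoxy donor and the doubly substituted tether are the untested elements. The dihydrofuran closes as the five-membered ring imposed by the three-atom O1–C2–C3 tether fixed to the diene terminus (fused, type 1 intramolecular cycloaddition, so bonding to C3 and C6 is the only possible orientation), and the benzene ring closes by the [4+2]/retro-[4+2] pair. No stereocentre is created: C2 and C3 lie on the tether, are not touched, and their anti relation becomes the trans relation of 16, while the bridgehead centres of 15 vanish with N2. The step needs chemoselectivity for cycloaddition over heterolysis or retro-ene cleavage of the benzylic pyridazinyl ether. The chlorine at C6 lowers the diene LUMO, the two tether substituents favour the folded rotamer, and the apolar, base-buffered, dilute medium disfavours ion-pair formation.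

Step 9
Reactants: 16 (2R,3S)-2-(4-BnO-3-methoxyphenyl)-5-chloro-7-methoxy-3-(TIPSOCH2)-2,3-dihydro-1-benzofuran
Product: 18 [(2R,3S)-2-(4-BnO-3-methoxyphenyl)-7-methoxy-3-(TIPSOCH2)-2,3-dihydro-1-benzofuran-5-yl]methanol, via benzylic acetate 17 (not isolated)
Conditions: KF3BCH2OAc (1.5 equiv), Pd(dba)2 (5 mol %), RuPhos (10 mol %), Na2CO3, dioxane/H2O 10:1, 100 °C
Reagents that add atoms: potassium (acetoxymethyl)trifluoroborate CC(=O)OC[B-](F)(F)F.[K+]
Why: Suzuki–Miyaura coupling of the electron-rich aryl chloride, made possible by the bulky dialkylbiarylphosphine, followed by hydrolysis of the acetate in the basic aqueous medium.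

Step 10
Reactants: 18 [(2R,3S)-2-(4-BnO-3-methoxyphenyl)-7-methoxy-3-(TIPSOCH2)-2,3-dihydro-1-benzofuran-5-yl]methanol
Product: 19 (2R,3S)-5-(bromomethyl)-2-(4-BnO-3-methoxyphenyl)-7-methoxy-3-(TIPSOCH2)-2,3-dihydro-1-benzofuran
Conditions: CBr4, PPh3, CH2Cl2, 0 °C; filtered through a short silica pad and used at once
Reagents that add atoms: tetrabromomethane BrC(Br)(Br)Br
Why: The Appel reaction is neutral, so the acid-labile 2-aryl dihydrobenzofuran and the silyl ether should survive.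

Step 11
Reactants: 20 3-bromo-4-hydroxy-5-methoxybenzaldehyde (5-bromovanillin)
Product: 21 4-(benzyloxy)-3-bromo-5-methoxybenzaldehyde
Conditions: BnBr, K2CO3, DMF, 50 °C
Reagents that add atoms: benzyl bromide BrCc1ccccc1
Why: Williamson etherification of the phenoxide.

Step 12
Reactants: 21 4-(benzyloxy)-3-bromo-5-methoxybenzaldehyde; 22 dimethyl succinate
Product: 24 (E)-4-[4-(benzyloxy)-3-bromo-5-methoxyphenyl]-3-(methoxycarbonyl)but-3-enoic acid, via paraconate 23 (not isolated)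
Conditions: NaOMe, MeOH, reflux; then aq HCl
Reagents that add atoms: none
Why: Stobbe condensation: aldol addition, lactonisation to 23 and E1cB ring opening give the itaconate half-ester whose ester sits on the carbon that will carry the lactone CH2O.

Step 13
Reactants: 24 (E)-4-[4-(benzyloxy)-3-bromo-5-methoxyphenyl]-3-(methoxycarbonyl)but-3-enoic acid
Product: 25 (3S)-3-{[4-(benzyloxy)-3-bromo-5-methoxyphenyl]methyl}-4-methoxy-4-oxobutanoic acid
Conditions: [Rh(cod)((R,R)-Et-DuPhos)]BF4 (1 mol %), H2 (5 bar), NaOMe (0.1 equiv), MeOH, rt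
Reagents that add atoms: none
Why: Rh-catalysed asymmetric hydrogenation of a β-aryl itaconate half-ester, in which the carboxylate chelates rhodium as the amide does in enamide hydrogenation; the R,R ligand should give the S acid, and the cationic catalyst leaves the aryl bromide and the benzyl ether alone.

Step 14
Reactants: 25 (3S)-3-{[4-(benzyloxy)-3-bromo-5-methoxyphenyl]methyl}-4-methoxy-4-oxobutanoic acid
Product: 27 (4S)-4-{[4-(benzyloxy)-3-bromo-5-methoxyphenyl]methyl}oxolan-2-one, via potassium hydroxy carboxylate 26 (not isolated)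
Conditions: KOH (1.0 equiv), EtOH; CaCl2, NaBH4, −10 °C → rt; then 2 M HCl; recrystallise
Reagents that add atoms: none
Why: Ca(BH4)2 reduces the ester but not the carboxylate, and acidification lactonises the γ-hydroxy acid without touching the stereocentre; crystallisation should raise the enantiomeric purity before the arm is built.

Step 15
Reactants: 27 (4S)-4-{[4-(benzyloxy)-3-bromo-5-methoxyphenyl]methyl}oxolan-2-one
Product: 28 tert-butyl 2-[2-(benzyloxy)-3-methoxy-5-{[(3S)-5-oxooxolan-3-yl]methyl}phenyl]acetate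
Conditions: BrZnCH2CO2t-Bu (1.5 equiv), Pd(dba)2 (2 mol %), P(t-Bu)3 (4 mol %), THF, rt → 50 °C
Reagents that add atoms: (2-tert-butoxy-2-oxoethyl)zinc bromide CC(C)(C)OC(=O)C[Zn]Br
Why: Pd-catalysed α-arylation of a Reformatsky reagent (Negishi-type coupling); the zinc enolate neither adds to nor deprotonates the lactone.

Step 16
Reactants: 28 tert-butyl 2-[2-(benzyloxy)-3-methoxy-5-{[(3S)-5-oxooxolan-3-yl]methyl}phenyl]acetate
Product: 29 2-[2-(benzyloxy)-3-methoxy-5-{[(3S)-5-oxooxolan-3-yl]methyl}phenyl]acetic acid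
Conditions: TFA/CH2Cl2 1:4, 0 °C → rt
Reagents that add atoms: none
Why: Acidolysis of the tert-butyl ester with loss of isobutene; lactone and aryl benzyl ether tolerate brief TFA, and no acid-labile benzylic alcohol is present yet.

Step 17
Reactants: 29 2-[2-(benzyloxy)-3-methoxy-5-{[(3S)-5-oxooxolan-3-yl]methyl}phenyl]acetic acid
Product: 31 (4S)-4-benzyl-3-{2-[2-(benzyloxy)-3-methoxy-5-{[(3S)-5-oxooxolan-3-yl]methyl}phenyl]acetyl}-1,3-oxazolidin-2-one, via mixed pivalic anhydride 30 (not isolated)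
Conditions: PivCl, Et3N, THF, −20 °C; then (S)-4-benzyloxazolidin-2-one, LiCl, −20 °C → rt
Reagents that add atoms: (4S)-4-benzyl-1,3-oxazolidin-2-one O=C1N[C@@H](Cc2ccccc2)CO1
Why: N-acylation of the oxazolidinone through the mixed anhydride under LiCl/Et3N conditions, mild enough for the lactone.

Step 18
Reactants: 31 (4S)-4-benzyl-3-{2-[2-(benzyloxy)-3-methoxy-5-{[(3S)-5-oxooxolan-3-yl]methyl}phenyl]acetyl}-1,3-oxazolidin-2-one; 8 4-(benzyloxy)-3-methoxybenzaldehyde
Product: 32 (4S)-4-benzyl-3-[(2R,3S)-2-[2-(benzyloxy)-3-methoxy-5-{[(3S)-5-oxooxolan-3-yl]methyl}phenyl]-3-(4-BnO-3-methoxyphenyl)-3-(trimethylsilyloxy)propanoyl]-1,3-oxazolidin-2-one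
Conditions: MgCl2 (0.2 equiv), Et3N (2 equiv), TMSCl (1.5 equiv), EtOAc, rt
Reagents that add atoms: chlorotrimethylsilane C[Si](C)(C)Cl
Why: Magnesium-catalysed Evans anti-aldol reaction: the chelated magnesium Z-enolate is attacked on the face away from the benzyl group through a boat transition state, which sets C2 as R and the carbinol carbon as S (anti), and silylation of the aldolate turns the catalyst over and blocks retro-aldol cleavage.

Step 19
Reactants: 32 (4S)-4-benzyl-3-[(2R,3S)-2-[2-(benzyloxy)-3-methoxy-5-{[(3S)-5-oxooxolan-3-yl]methyl}phenyl]-3-(4-BnO-3-methoxyphenyl)-3-(trimethylsilyloxy)propanoyl]-1,3-oxazolidin-2-one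
Product: 34 (4S)-4-{[4-(benzyloxy)-3-[(1S,2S)-1-(4-BnO-3-methoxyphenyl)-1,3-dihydroxypropan-2-yl]-5-methoxyphenyl]methyl}oxolan-2-one, via silyl ether alcohol 33 (not isolated)
Conditions: NaBH4, THF/H2O 4:1, 0 °C → rt; then 10% aq citric acid
Reagents that add atoms: none
Why: Borohydride removes the auxiliary reductively because the exocyclic imide carbonyl is far more electrophilic than the γ-lactone, and the mild acid work-up hydrolyses the TMS ether; the descriptor of the former α-carbon changes from R to S only because CH2OH ranks below the carbinol carbon.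

Step 20
Reactants: 34 (4S)-4-{[4-(benzyloxy)-3-[(1S,2S)-1-(4-BnO-3-methoxyphenyl)-1,3-dihydroxypropan-2-yl]-5-methoxyphenyl]methyl}oxolan-2-one
Product: 35 (4S)-4-{[4-(benzyloxy)-3-[(4S,5S)-4-(4-BnO-3-methoxyphenyl)-2,2-di-tert-butyl-1,3,2-dioxasilinan-5-yl]-5-methoxyphenyl]methyl}oxolan-2-one
Conditions: t-Bu2Si(OTf)2, 2,6-lutidine, CH2Cl2, 0 °C
Reagents that add atoms: di-tert-butylsilyl bis(trifluoromethanesulfonate) CC(C)(C)[Si](OS(=O)(=O)C(F)(F)F)(OS(=O)(=O)C(F)(F)F)C(C)(C)C
Why: The 1,3-diol is tied up as a cyclic silylene under basic conditions, which avoids acid at the electron-rich benzylic carbinol; the anti diol gives the trans-4,5-diaryl dioxasilinane.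

Step 21
Reactants: 35 (4S)-4-{[4-(benzyloxy)-3-[(4S,5S)-4-(4-BnO-3-methoxyphenyl)-2,2-di-tert-butyl-1,3,2-dioxasilinan-5-yl]-5-methoxyphenyl]methyl}oxolan-2-one; 19 (2R,3S)-5-(bromomethyl)-2-(4-BnO-3-methoxyphenyl)-7-methoxy-3-(TIPSOCH2)-2,3-dihydro-1-benzofuran
Product: 37 (3S,4S)-3-{[(2R,3S)-2-(4-BnO-3-methoxyphenyl)-7-methoxy-3-(TIPSOCH2)-2,3-dihydro-1-benzofuran-5-yl]methyl}-4-{[4-(benzyloxy)-3-[(4S,5S)-4-(4-BnO-3-methoxyphenyl)-2,2-di-tert-butyl-1,3,2-dioxasilinan-5-yl]-5-methoxyphenyl]methyl}oxolan-2-one, via lithium enolate 36 (not isolated)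
Conditions: LiHMDS (1.05 equiv), THF, −78 °C; then 19 (1.1 equiv), DMPU, −78 → −30 °C
Reagents that add atoms: none
Why: The lithium lactone enolate is alkylated on the face opposite the C4 arylmethyl group, the standard entry to trans-2,3-dibenzylbutyrolactones, which sets C3 as S.

Step 22
Reactants: 37 the coupled, fully protected lactone
Product: 38 (3S,4S)-3-{[(2R,3S)-2-(4-BnO-3-methoxyphenyl)-3-(hydroxymethyl)-7-methoxy-2,3-dihydro-1-benzofuran-5-yl]methyl}-4-{[4-(benzyloxy)-3-[(1S,2S)-1-(4-BnO-3-methoxyphenyl)-1,3-dihydroxypropan-2-yl]-5-methoxyphenyl]methyl}oxolan-2-one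
Conditions: TBAF/AcOH 1:1 (6 equiv), THF, rt
Reagents that add atoms: none
Why: Buffered fluoride cleaves the TIPS ether and the silylene at silicon without acid or strong base, so the benzylic alcohol and the lactone should be kept.

Step 23
Reactants: 38 the tribenzyl ether triol
Product: 39 (3S,4S)-3-{[(2R,3S)-2-(4-hydroxy-3-methoxyphenyl)-3-(hydroxymethyl)-7-methoxy-2,3-dihydro-1-benzofuran-5-yl]methyl}-4-({3-[(1S,2S)-1,3-dihydroxy-1-(4-hydroxy-3-methoxyphenyl)propan-2-yl]-4-hydroxy-5-methoxyphenyl}methyl)oxolan-2-one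
Conditions: H2 (1 atm), 10% Pd/C, EtOAc/EtOH 1:1, rt; stopped at full conversion
Reagents that add atoms: none
Why: Neutral hydrogenolysis removes the three aryl benzyl ethers much faster than it attacks the benzylic C–O bonds of the carbinol and the dihydrofuran, and no acid is present that could close the free arm to a second dihydrobenzofuran.

**Compound list**

1 | methyl glycolate | COC(=O)CO | starting material
2 | methyl (triisopropylsilyloxy)acetate | COC(=O)CO[Si](C(C)C)(C(C)C)C(C)C | intermediate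
3 | ethynyltrimethylsilane | C#C[Si](C)(C)C | starting material
4 | lithium (trimethylsilyl)acetylide | [Li]C#C[Si](C)(C)C | intermediate (not isolated)
5 | 1-(triisopropylsilyloxy)-4-(trimethylsilyl)but-3-yn-2-one | CC(C)[Si](OCC(=O)C#C[Si](C)(C)C)(C(C)C)C(C)C | intermediate
6 | (R)-1-(triisopropylsilyloxy)-4-(trimethylsilyl)but-3-yn-2-ol | CC(C)[Si](OC[C@H](O)C#C[Si](C)(C)C)(C(C)C)C(C)C | intermediate
7 | (R)-1-(triisopropylsilyloxy)-4-(trimethylsilyl)but-3-yn-2-yl methanesulfonate | CC(C)[Si](OC[C@H](OS(C)(=O)=O)C#C[Si](C)(C)C)(C(C)C)C(C)C | intermediate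
8 | 4-(benzyloxy)-3-methoxybenzaldehyde | COc1cc(C=O)ccc1OCc1ccccc1 | starting material
9 | (M)-[4-(triisopropylsilyloxy)-1-(trimethylsilyl)buta-1,2-dien-1-yl]indium iodide methanesulfonate | [In](I)(OS(C)(=O)=O)C([Si](C)(C)C)=[C@]=C([H])CO[Si](C(C)C)(C(C)C)C(C)C | intermediate (not isolated)
10 | (1R,2S)-1-[4-(benzyloxy)-3-methoxyphenyl]-2-[(triisopropylsilyloxy)methyl]-4-(trimethylsilyl)but-3-yn-1-ol | O[C@@H](c1ccc(OCc2ccccc2)c(OC)c1)[C@H](CO[Si](C(C)C)(C(C)C)C(C)C)C#C[Si](C)(C)C | intermediate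
11 | (1R,2S)-1-[4-(benzyloxy)-3-methoxyphenyl]-2-[(triisopropylsilyloxy)methyl]but-3-yn-1-ol | O[C@@H](c1ccc(OCc2ccccc2)c(OC)c1)[C@H](CO[Si](C(C)C)(C(C)C)C(C)C)C#C | intermediate
12 | 3,6-dichloro-4-methoxypyridazine | COc1cc(Cl)nnc1Cl | starting material
13 | sodium (1R,2S)-1-[4-(benzyloxy)-3-methoxyphenyl]-2-[(triisopropylsilyloxy)methyl]but-3-yn-1-olate | [Na+].[O-][C@@H](c1ccc(OCc2ccccc2)c(OC)c1)[C@H](CO[Si](C(C)C)(C(C)C)C(C)C)C#C | intermediate (not isolated)
14 | 6-chloro-4-methoxy-3-{[(1R,2S)-1-[4-(benzyloxy)-3-methoxyphenyl]-2-[(triisopropylsilyloxy)methyl]but-3-yn-1-yl]oxy}pyridazine | COc1cc(Cl)nnc1O[C@@H](c1ccc(OCc2ccccc2)c(OC)c1)[C@H](CO[Si](C(C)C)(C(C)C)C(C)C)C#C | intermediate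
15 | [4+2] adduct of 14: 2,3-diazabicyclo[2.2.2]octa-2,5,7-triene with Cl and the ether oxygen at the bridgeheads, fused to the oxolane (either bridgehead diastereomer gives the same arene) | COC1=CC2(Cl)N=NC13O[C@@H](c4ccc(OCc5ccccc5)c(OC)c4)[C@H](CO[Si](C(C)C)(C(C)C)C(C)C)C3=C2 | intermediate (not isolated)
16 | (2R,3S)-2-[4-(benzyloxy)-3-methoxyphenyl]-5-chloro-7-methoxy-3-[(triisopropylsilyloxy)methyl]-2,3-dihydro-1-benzofuran | Clc1cc(OC)c2c(c1)[C@@H](CO[Si](C(C)C)(C(C)C)C(C)C)[C@H](c1ccc(OCc3ccccc3)c(OC)c1)O2 | intermediate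
17 | [(2R,3S)-2-[4-(benzyloxy)-3-methoxyphenyl]-7-methoxy-3-[(triisopropylsilyloxy)methyl]-2,3-dihydro-1-benzofuran-5-yl]methyl acetate | CC(=O)OCc1cc(OC)c2c(c1)[C@@H](CO[Si](C(C)C)(C(C)C)C(C)C)[C@H](c1ccc(OCc3ccccc3)c(OC)c1)O2 | intermediate (not isolated)
18 | [(2R,3S)-2-[4-(benzyloxy)-3-methoxyphenyl]-7-methoxy-3-[(triisopropylsilyloxy)methyl]-2,3-dihydro-1-benzofuran-5-yl]methanol | OCc1cc(OC)c2c(c1)[C@@H](CO[Si](C(C)C)(C(C)C)C(C)C)[C@H](c1ccc(OCc3ccccc3)c(OC)c1)O2 | intermediate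
19 | (2R,3S)-5-(bromomethyl)-2-[4-(benzyloxy)-3-methoxyphenyl]-7-methoxy-3-[(triisopropylsilyloxy)methyl]-2,3-dihydro-1-benzofuran | BrCc1cc(OC)c2c(c1)[C@@H](CO[Si](C(C)C)(C(C)C)C(C)C)[C@H](c1ccc(OCc3ccccc3)c(OC)c1)O2 | intermediate
20 | 3-bromo-4-hydroxy-5-methoxybenzaldehyde (5-bromovanillin) | COc1cc(C=O)cc(Br)c1O | starting material
21 | 4-(benzyloxy)-3-bromo-5-methoxybenzaldehyde | COc1cc(C=O)cc(Br)c1OCc1ccccc1 | intermediate
22 | dimethyl succinate | COC(=O)CCC(=O)OC | starting material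
23 | methyl 2-[4-(benzyloxy)-3-bromo-5-methoxyphenyl]-5-oxooxolane-3-carboxylate (mixture of stereoisomers) | COC(=O)C1CC(=O)OC1c1cc(Br)c(OCc2ccccc2)c(OC)c1 | intermediate (not isolated)
24 | (E)-4-[4-(benzyloxy)-3-bromo-5-methoxyphenyl]-3-(methoxycarbonyl)but-3-enoic acid | COC(=O)/C(CC(=O)O)=C/c1cc(Br)c(OCc2ccccc2)c(OC)c1 | intermediate
25 | (3S)-3-{[4-(benzyloxy)-3-bromo-5-methoxyphenyl]methyl}-4-methoxy-4-oxobutanoic acid | COC(=O)[C@@H](Cc1cc(Br)c(OCc2ccccc2)c(OC)c1)CC(=O)O | intermediate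
26 | potassium (3S)-3-{[4-(benzyloxy)-3-bromo-5-methoxyphenyl]methyl}-4-hydroxybutanoate | OC[C@@H](Cc1cc(Br)c(OCc2ccccc2)c(OC)c1)CC(=O)[O-].[K+] | intermediate (not isolated)
27 | (4S)-4-{[4-(benzyloxy)-3-bromo-5-methoxyphenyl]methyl}oxolan-2-one | O=C1C[C@H](Cc2cc(Br)c(OCc3ccccc3)c(OC)c2)CO1 | intermediate
28 | tert-butyl 2-[2-(benzyloxy)-3-methoxy-5-{[(3S)-5-oxooxolan-3-yl]methyl}phenyl]acetate | CC(C)(C)OC(=O)Cc1cc(C[C@@H]2COC(=O)C2)cc(OC)c1OCc1ccccc1 | intermediate
29 | 2-[2-(benzyloxy)-3-methoxy-5-{[(3S)-5-oxooxolan-3-yl]methyl}phenyl]acetic acid | OC(=O)Cc1cc(C[C@@H]2COC(=O)C2)cc(OC)c1OCc1ccccc1 | intermediate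
30 | mixed anhydride of 29 and pivalic acid | CC(C)(C)C(=O)OC(=O)Cc1cc(C[C@@H]2COC(=O)C2)cc(OC)c1OCc1ccccc1 | intermediate (not isolated)
31 | (4S)-4-benzyl-3-{2-[2-(benzyloxy)-3-methoxy-5-{[(3S)-5-oxooxolan-3-yl]methyl}phenyl]acetyl}-1,3-oxazolidin-2-one | O=C(Cc1cc(C[C@@H]2COC(=O)C2)cc(OC)c1OCc1ccccc1)N1[C@@H](Cc2ccccc2)COC1=O | intermediate
32 | (4S)-4-benzyl-3-[(2R,3S)-2-[2-(benzyloxy)-3-methoxy-5-{[(3S)-5-oxooxolan-3-yl]methyl}phenyl]-3-[4-(benzyloxy)-3-methoxyphenyl]-3-(trimethylsilyloxy)propanoyl]-1,3-oxazolidin-2-one | COc1cc([C@@H](O[Si](C)(C)C)[C@H](C(=O)N2[C@@H](Cc3ccccc3)COC2=O)c2cc(C[C@@H]3COC(=O)C3)cc(OC)c2OCc2ccccc2)ccc1OCc1ccccc1 | intermediate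
33 | (4S)-4-{[4-(benzyloxy)-3-[(1S,2S)-1-[4-(benzyloxy)-3-methoxyphenyl]-3-hydroxy-1-(trimethylsilyloxy)propan-2-yl]-5-methoxyphenyl]methyl}oxolan-2-one | COc1cc([C@@H](O[Si](C)(C)C)[C@H](CO)c2cc(C[C@@H]3COC(=O)C3)cc(OC)c2OCc2ccccc2)ccc1OCc1ccccc1 | intermediate (not isolated)
34 | (4S)-4-{[4-(benzyloxy)-3-[(1S,2S)-1-[4-(benzyloxy)-3-methoxyphenyl]-1,3-dihydroxypropan-2-yl]-5-methoxyphenyl]methyl}oxolan-2-one | COc1cc([C@@H](O)[C@H](CO)c2cc(C[C@@H]3COC(=O)C3)cc(OC)c2OCc2ccccc2)ccc1OCc1ccccc1 | intermediate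
35 | (4S)-4-{[4-(benzyloxy)-3-[(4S,5S)-4-[4-(benzyloxy)-3-methoxyphenyl]-2,2-di-tert-butyl-1,3,2-dioxasilinan-5-yl]-5-methoxyphenyl]methyl}oxolan-2-one | COc1cc([C@H]2O[Si](C(C)(C)C)(C(C)(C)C)OC[C@@H]2c4cc(C[C@@H]3COC(=O)C3)cc(OC)c4OCc4ccccc4)ccc1OCc1ccccc1 | intermediate
36 | lithium enolate of 35 | COc1cc([C@H]2O[Si](C(C)(C)C)(C(C)(C)C)OC[C@@H]2c4cc(C[C@@H]3COC(O[Li])=C3)cc(OC)c4OCc4ccccc4)ccc1OCc1ccccc1 | intermediate (not isolated)
37 | (3S,4S)-3-{[(2R,3S)-2-[4-(benzyloxy)-3-methoxyphenyl]-7-methoxy-3-[(triisopropylsilyloxy)methyl]-2,3-dihydro-1-benzofuran-5-yl]methyl}-4-{[4-(benzyloxy)-3-[(4S,5S)-4-[4-(benzyloxy)-3-methoxyphenyl]-2,2-di-tert-butyl-1,3,2-dioxasilinan-5-yl]-5-methoxyphenyl]methyl}oxolan-2-one | COc1cc([C@H]2O[Si](C(C)(C)C)(C(C)(C)C)OC[C@@H]2c4cc(C[C@@H]3COC(=O)[C@H]3Cc3cc(OC)c5c(c3)[C@@H](CO[Si](C(C)C)(C(C)C)C(C)C)[C@H](c3ccc(OCc6ccccc6)c(OC)c3)O5)cc(OC)c4OCc4ccccc4)ccc1OCc1ccccc1 | intermediate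
38 | (3S,4S)-3-{[(2R,3S)-2-[4-(benzyloxy)-3-methoxyphenyl]-3-(hydroxymethyl)-7-methoxy-2,3-dihydro-1-benzofuran-5-yl]methyl}-4-{[4-(benzyloxy)-3-[(1S,2S)-1-[4-(benzyloxy)-3-methoxyphenyl]-1,3-dihydroxypropan-2-yl]-5-methoxyphenyl]methyl}oxolan-2-one | COc1cc([C@@H](O)[C@H](CO)c2cc(C[C@@H]3COC(=O)[C@H]3Cc3cc(OC)c4c(c3)[C@@H](CO)[C@H](c3ccc(OCc5ccccc5)c(OC)c3)O4)cc(OC)c2OCc2ccccc2)ccc1OCc1ccccc1 | intermediate
39 | (3S,4S)-3-{[(2R,3S)-2-(4-hydroxy-3-methoxyphenyl)-3-(hydroxymethyl)-7-methoxy-2,3-dihydro-1-benzofuran-5-yl]methyl}-4-({3-[(1S,2S)-1,3-dihydroxy-1-(4-hydroxy-3-methoxyphenyl)propan-2-yl]-4-hydroxy-5-methoxyphenyl}methyl)oxolan-2-one (CNP0199264.1) | COc1cc([C@@H](O)[C@H](CO)c2cc(C[C@@H]3COC(=O)[C@H]3Cc3cc(OC)c4c(c3)[C@@H](CO)[C@H](c3ccc(O)c(OC)c3)O4)cc(OC)c2O)ccc1O | target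

**Count and risks**

Total step count: 23. Longest linear sequence: 13 steps (steps 1–10 and 21–23; the ring A branch, steps 11–20 and 21–23, is equally long).

Steps most likely to fail:

1. Step 8. Thermal heterolysis or retro-ene cleavage of the benzylic C–O bond of the pyridazinyl ether may outrun the cycloaddition, which the C4 methoxy donor slows. Fallback: buy ring B as an arene and close only the dihydrofuran; it sets out from aldehyde 8 and returns at 16. Commercial 4-chloro-2-methoxyphenol is brominated with NBS to 2-bromo-4-chloro-6-methoxyphenol F1 and O-allylated to 2-(allyloxy)-1-bromo-5-chloro-3-methoxybenzene F2. Coupling at bromine with the Reformatsky reagent as in step 15 gives tert-butyl 2-[2-(allyloxy)-5-chloro-3-methoxyphenyl]acetate F3, and TFA gives 2-[2-(allyloxy)-5-chloro-3-methoxyphenyl]acetic acid F4. Acylation as in step 17 gives the (4S)-4-benzyloxazolidinone imide F5, and the anti-aldol reaction of step 18 with 8 gives the silylated (2R,3S) adduct F6. LiBH4 and mild acid give (1S,2S)-2-[2-(allyloxy)-5-chloro-3-methoxyphenyl]-1-[4-(benzyloxy)-3-methoxyphenyl]propane-1,3-diol F7, TIPSCl/imidazole gives its primary TIPS ether F8, and Pd(PPh3)4/morpholine gives the free phenol F9. Mitsunobu closure (PPh3, DIAD) by the phenol with inversion at the benzylic carbinol turns the anti diol into trans-dihydrobenzofuran 16.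

2. Step 7. Substitution may occur at C6 in place of C3, or the silyl group may migrate to the alkoxide before O-arylation. Fallback: make the leaving groups different instead of relying on the ring electronics; it sets out from alcohol 11 (as alkoxide 13) and returns at 14. Commercial 4-bromo-6-chloropyridazin-3-amine and NaOMe give 6-chloro-4-methoxypyridazin-3-amine F10, whose methoxy position is fixed by the amine. Diazotisation with t-BuONO in the presence of MeSSMe gives 6-chloro-4-methoxy-3-(methylsulfanyl)pyridazine F11, and mCPBA gives 6-chloro-3-(methanesulfonyl)-4-methoxypyridazine F12. Alkoxide 13 then displaces methanesulfinate at C3 in preference to chloride at C6 and gives 14.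

3. Step 5. Anti selectivity may erode with an aromatic aldehyde, and the allenylmetal may racemise or eliminate. Fallback: transfer the axis through boron and a closed chair transition state; it sets out from alcohol 6 and returns at 10. Alcohol 6 and methyl chloroformate/pyridine give methyl (R)-1-(triisopropylsilyloxy)-4-(trimethylsilyl)but-3-yn-2-yl carbonate F13. Copper-catalysed anti-SN2' borylation (CuCl, NaOt-Bu, Xantphos, B2pin2, THF) gives the (P)-allenylboronic pinacol ester F14. Brønsted acid-catalysed allenylboration of aldehyde 8 (diphenyl phosphate, toluene, rt) should then give 10.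

Further compounds
F1 | step 8 | 2-bromo-4-chloro-6-methoxyphenol | COc1cc(Cl)cc(Br)c1O
F2 | step 8 | 2-(allyloxy)-1-bromo-5-chloro-3-methoxybenzene | C=CCOc1c(Br)cc(Cl)cc1OC
F3 | step 8 | tert-butyl 2-[2-(allyloxy)-5-chloro-3-methoxyphenyl]acetate | CC(C)(C)OC(=O)Cc1cc(Cl)cc(OC)c1OCC=C
F4 | step 8 | 2-[2-(allyloxy)-5-chloro-3-methoxyphenyl]acetic acid | OC(=O)Cc1cc(Cl)cc(OC)c1OCC=C
F5 | step 8 | (4S)-3-{2-[2-(allyloxy)-5-chloro-3-methoxyphenyl]acetyl}-4-benzyl-1,3-oxazolidin-2-one | O=C(Cc1cc(Cl)cc(OC)c1OCC=C)N1[C@@H](Cc2ccccc2)COC1=O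
F6 | step 8 | (4S)-3-[(2R,3S)-2-[2-(allyloxy)-5-chloro-3-methoxyphenyl]-3-[4-(benzyloxy)-3-methoxyphenyl]-3-(trimethylsilyloxy)propanoyl]-4-benzyl-1,3-oxazolidin-2-one | COc1cc([C@@H](O[Si](C)(C)C)[C@H](C(=O)N2[C@@H](Cc3ccccc3)COC2=O)c2cc(Cl)cc(OC)c2OCC=C)ccc1OCc1ccccc1
F7 | step 8 | (1S,2S)-2-[2-(allyloxy)-5-chloro-3-methoxyphenyl]-1-[4-(benzyloxy)-3-methoxyphenyl]propane-1,3-diol | COc1cc([C@@H](O)[C@H](CO)c2cc(Cl)cc(OC)c2OCC=C)ccc1OCc1ccccc1
F8 | step 8 | (1S,2S)-2-[2-(allyloxy)-5-chloro-3-methoxyphenyl]-1-[4-(benzyloxy)-3-methoxyphenyl]-3-(triisopropylsilyloxy)propan-1-ol | COc1cc([C@@H](O)[C@H](CO[Si](C(C)C)(C(C)C)C(C)C)c2cc(Cl)cc(OC)c2OCC=C)ccc1OCc1ccccc1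
F9 | step 8 | 2-[(1S,2S)-1-[4-(benzyloxy)-3-methoxyphenyl]-1-hydroxy-3-(triisopropylsilyloxy)propan-2-yl]-4-chloro-6-methoxyphenol | COc1cc([C@@H](O)[C@H](CO[Si](C(C)C)(C(C)C)C(C)C)c2cc(Cl)cc(OC)c2O)ccc1OCc1ccccc1
F10 | step 7 | 6-chloro-4-methoxypyridazin-3-amine | COc1cc(Cl)nnc1N
F11 | step 7 | 6-chloro-4-methoxy-3-(methylsulfanyl)pyridazine | COc1cc(Cl)nnc1SC
F12 | step 7 | 6-chloro-3-(methanesulfonyl)-4-methoxypyridazine | COc1cc(Cl)nnc1S(C)(=O)=O
F13 | step 5 | methyl (R)-1-(triisopropylsilyloxy)-4-(trimethylsilyl)but-3-yn-2-yl carbonate | COC(=O)O[C@@H](CO[Si](C(C)C)(C(C)C)C(C)C)C#C[Si](C)(C)C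
F14 | step 5 | (P)-4,4,5,5-tetramethyl-2-[4-(triisopropylsilyloxy)-1-(trimethylsilyl)buta-1,2-dien-1-yl]-1,3,2-dioxaborolane | CC1(C)OB(OC1(C)C)C([Si](C)(C)C)=[C@]=C([H])CO[Si](C(C)C)(C(C)C)C(C)C
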